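A direct plan would buy both arenes and join them by SNAr: the phenoxide of 3-(benzyloxy)-2-hydroxy-5-methylbenzaldehyde A1 would displace fluoride from benzyl 6-fluoro-3-formyl-2-methoxybenzoate A2 to give the diaryl ether dialdehyde A3.
Both aldehydes of A3 would then be converted into dimethyl acetals to give the bis(dimethyl acetal) A4, the ring A acetal would be methallylated enantioselectively to set the methyl ether stereocentre, and hydrogenation plus acetal hydrolysis would finish.
Weak point 1, the enantioselective methallylation of one of two dimethyl acetals: it would have to be enantioselective and site-selective at once, and no catalytic allylsilane addition to an acyclic acetal is known to give that control.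
Weak point 2, the acetal formation, hydrolysis and re-formation on ring A (for the metalation of the fluoroarene, the SNAr and the allylation): three operations that build nothing.
Weak point 3, the final hydrogenation: it would have to saturate an alkene and cleave two benzyl groups next to a doubly donor-activated benzylic methyl ether, and it is followed by acid that can ionise the same ether.

**Retrosynthetic overview**
- Ring A is made last. Its C1(CO2H)–C6(O-aryl)–C5–C4 edge comes from a 3-allyloxycarbonyl-4-aryloxy-2-pyrone that already carries ring B on oxygen, and its C2(O)–C3(side chain) edge comes from a siloxyalkyne. An inverse-electron-demand Diels–Alder reaction forms the C1–C2 and C3–C4 bonds, and loss of CO2 aromatises.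
- Ring order: ring B (bought), then the pyrone ring (from a malonate and 3-ethoxyacryloyl chloride), then ring A (from the pyrone). No two arenes are ever coupled.
- The (R) stereocentre is bought as D-leucic acid and carried into the alkyne by a Kowalski homologation, so no asymmetric C–C bond formation is needed, and it is never alpha to a carbonyl group after that.
- No acetals are used. The only protecting groups are two allyl groups, removed together by zerovalent palladium under neutral conditions, so there is no late hydrogenation.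

Key step: step 8

Remark: (2R)-2-hydroxy-4-methylpentanoic acid (D-leucic acid) is taken as commercial; it would otherwise come from D-leucine by nitrous acid deamination, which proceeds with retention.

Step 1
Reactants: 1 2-hydroxy-3-methoxy-5-methylbenzaldehyde
Product: 2 2,3-dihydroxy-5-methylbenzaldehyde
Conditions: BBr3 (2.2 equiv), CH2Cl2, −78 °C to rt; then H2O, 0 °C
Reagents that add atoms: none
Why: Lewis acid cleavage of an aryl methyl ether, in which boron binds the phenol/methoxy pair and bromide removes the methyl group by SN2, while the aldehyde is untouched.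

Step 2
Reactants: 2 2,3-dihydroxy-5-methylbenzaldehyde; 3 allyl bromide
Product: 4 2-hydroxy-5-methyl-3-(prop-2-en-1-yloxy)benzaldehyde
Conditions: NaH (2.2 equiv), DMSO, rt; 3 (1.0 equiv), rt; 1 M HCl work-up
Reagents that add atoms: allyl bromide (3), C=CCBr
Why: Regioselective Williamson etherification of the dianion, in which the 2-oxide is delocalised into the ortho formyl group and chelated to sodium, so the single equivalent of allyl bromide should alkylate the more basic 3-oxide.

Step 3
Reactants: 5 di(prop-2-en-1-yl) propanedioate (diallyl malonate); 6 (2E)-3-ethoxyprop-2-enoyl chloride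
Product: 7 di(prop-2-en-1-yl) 2-[(2E)-3-ethoxyprop-2-enoyl]propanedioate
Conditions: MgCl2 (1.1 equiv), Et3N (2.2 equiv), MeCN, 0 °C to rt; cold 1 M HCl work-up
Reagents that add atoms: (2E)-3-ethoxyprop-2-enoyl chloride (6), CCO/C=C/C(=O)Cl
Why: C-acylation of a magnesium malonate enolate formed by soft enolisation (Rathke conditions); the acidic tricarbonyl product stays bound to magnesium, which should stop O-acylation and double acylation.

Step 4
Reactants: 7 di(prop-2-en-1-yl) 2-[(2E)-3-ethoxyprop-2-enoyl]propanedioate
Product: 8 prop-2-en-1-yl 4-hydroxy-2-oxo-2H-pyran-3-carboxylate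
Conditions: CF3CO2H–H2O (9:1), 0 °C to rt
Reagents that add atoms: water, O
Why: Acid hydrolysis of the beta-ethoxyvinyl ketone should unmask a formyl ketone whose (Z)-enol closes onto one allyl ester (6-exo-trig lactonisation with loss of allyl alcohol), the same closure that gives 4-hydroxy-2-pyrones from 3,5-dioxo esters.

Step 5
Reactants: 8 prop-2-en-1-yl 4-hydroxy-2-oxo-2H-pyran-3-carboxylate; 4 2-hydroxy-5-methyl-3-(prop-2-en-1-yloxy)benzaldehyde
Product: 10 prop-2-en-1-yl 4-[2-formyl-4-methyl-6-(prop-2-en-1-yloxy)phenoxy]-2-oxo-2H-pyran-3-carboxylate, via 4-chloropyrone 9 (not isolated)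
Conditions: (COCl)2 (1.2 equiv), DMF (cat.), CH2Cl2, 0 °C to rt, evaporate; then 4 (1.0 equiv), K2CO3 (1.5 equiv), MeCN, 0 °C to rt
Reagents that add atoms: none
Why: Vilsmeier-type conversion of the vinylogous acid into the vinylogous acid chloride 9, then addition–elimination of the phenoxide at C4, which is beta to both carbonyl groups and bears the leaving group; the only free oxygen of 4 is the one ortho to the formyl group.

Step 6
Reactants: 11 (2R)-2-hydroxy-4-methylpentanoic acid
Product: 12 methyl (2R)-2-methoxy-4-methylpentanoate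
Conditions: MeI (6 equiv), Ag2O (2.5 equiv), MeCN, rt, dark
Reagents that add atoms: iodomethane, CI
Why: Purdie methylation converts the carboxyl and hydroxyl groups in one operation under non-basic conditions, so the alpha stereocentre should not be enolised.

Step 7
Reactants: 12 methyl (2R)-2-methoxy-4-methylpentanoate
Product: 14 {[(3R)-3-methoxy-5-methylhex-1-yn-1-yl]oxy}tri(propan-2-yl)silane, via lithium ynolate 13 (not isolated)
Conditions: CH2Br2 (2.2 equiv), lithium 2,2,6,6-tetramethylpiperidide (2.1 equiv), THF, −78 °C; then n-BuLi (3.5 equiv), −78 °C to rt; then i-Pr3SiOTf, −78 to 0 °C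
Reagents that add atoms: dibromomethane, BrCBr; triisopropylsilyl trifluoromethanesulfonate, CC(C)[Si](C(C)C)(C(C)C)OS(=O)(=O)C(F)(F)F
Why: Kowalski ester homologation, in which LiCHBr2 adds to the ester, the dibromo ketone enolate undergoes Br/Li exchange and the alpha-methoxyalkyl group shifts to the carbenoid carbon with retention to give ynolate 13, which the bulky silyl triflate traps on oxygen.

Step 8
Reactants: 10 prop-2-en-1-yl 4-[2-formyl-4-methyl-6-(prop-2-en-1-yloxy)phenoxy]-2-oxo-2H-pyran-3-carboxylate; 14 {[(3R)-3-methoxy-5-methylhex-1-yn-1-yl]oxy}tri(propan-2-yl)silane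
Product: 16 prop-2-en-1-yl 6-[2-formyl-4-methyl-6-(prop-2-en-1-yloxy)phenoxy]-3-[(1R)-1-methoxy-3-methylbutyl]-2-{[tri(propan-2-yl)silyl]oxy}benzoate, via bicyclic lactone cycloadduct 15 (not isolated)
Conditions: 14 (1.5 equiv), PhMe, 110 °C, sealed tube
Reagents that add atoms: none
Why: Inverse-electron-demand Diels–Alder reaction followed by cycloreversion: the HOMO of the siloxyalkyne, largest at the alkyl-bearing carbon, meets the LUMO of the pyrone, whose 2-oxo and 3-ester groups make C6 the electrophilic diene terminus, so the C6–C(alkyl) bond (C4–C3 of ring A) forms ahead of the C3–C(OSi) bond (C1–C2 of ring A), and the bridged lactone 15 then expels CO2 by retro-[4+2] to give the benzene ring. The closest known reaction type is the cycloaddition of 3-alkoxycarbonyl-2-pyrones with ketene acetals and ynamines, which gives salicylate ethers and anthranilates with the heteroatom next to the ester, and siloxyalkynes are established electron-rich 2π partners in thermal benzannulations. Ring A is the only ring closed, by an intermolecular [4+2] cycloaddition across C3 and C6 of the pyrone and aromatised by loss of the lactone bridge, so all six substituents of ring A are placed at once and no oxidation is needed. No stereocentre that survives is created (the bridgeheads of 15 vanish), and the (R) centre, a propargylic and then benzylic ether with no acidic neighbour, is carried through unchanged. The step needs regioselectivity, secured by this matched polarisation and by the branched chain going to the unsubstituted C6, and chemoselectivity for the diene over the aryl aldehyde, the two unactivated allyl groups and substitution at C4, secured by the absence of any Lewis acid and by the donor oxygen that deactivates C4.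

Step 9
Reactants: 16 prop-2-en-1-yl 6-[2-formyl-4-methyl-6-(prop-2-en-1-yloxy)phenoxy]-3-[(1R)-1-methoxy-3-methylbutyl]-2-{[tri(propan-2-yl)silyl]oxy}benzoate
Product: 17 prop-2-en-1-yl 6-[2-formyl-4-methyl-6-(prop-2-en-1-yloxy)phenoxy]-2-methoxy-3-[(1R)-1-methoxy-3-methylbutyl]benzoate
Conditions: CsF (3 equiv), MeI (5 equiv), DMF, rt
Reagents that add atoms: iodomethane, CI
Why: Fluoride cleaves the aryl silyl ether and the caesium phenoxide is methylated in the same flask (Williamson etherification), while the allyl ester, allyl ether and aldehyde should be inert.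

Step 10
Reactants: 17 prop-2-en-1-yl 6-[2-formyl-4-methyl-6-(prop-2-en-1-yloxy)phenoxy]-2-methoxy-3-[(1R)-1-methoxy-3-methylbutyl]benzoate
Product: 18 6-(2-formyl-6-hydroxy-4-methylphenoxy)-2-methoxy-3-[(1R)-1-methoxy-3-methylbutyl]benzoic acid
Conditions: Pd(PPh3)4 (5 mol%), p-TolSO2Na (2.5 equiv), THF–MeOH, rt; 0.5 M HCl work-up, 0 °C
Reagents that add atoms: none
Why: Tsuji–Trost deallylation, in which zerovalent palladium ionises both the allyl ester and the aryl allyl ether to π-allyl complexes that the sulfinate traps as a sulfone; the neutral conditions should spare the aldehyde and the benzylic methyl ether, so the (R) centre is kept and 18 is the target.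

**Compound list**

1 | 2-hydroxy-3-methoxy-5-methylbenzaldehyde | COc1cc(C)cc(C=O)c1O | starting material
2 | 2,3-dihydroxy-5-methylbenzaldehyde | O=Cc1cc(C)cc(O)c1O | intermediate
3 | allyl bromide (3-bromoprop-1-ene) | C=CCBr | starting material
4 | 2-hydroxy-5-methyl-3-(prop-2-en-1-yloxy)benzaldehyde | C=CCOc1cc(C)cc(C=O)c1O | intermediate
5 | di(prop-2-en-1-yl) propanedioate (diallyl malonate) | C=CCOC(=O)CC(=O)OCC=C | starting material
6 | (2E)-3-ethoxyprop-2-enoyl chloride | CCO/C=C/C(=O)Cl | starting material
7 | di(prop-2-en-1-yl) 2-[(2E)-3-ethoxyprop-2-enoyl]propanedioate | CCO/C=C/C(=O)C(C(=O)OCC=C)C(=O)OCC=C | intermediate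
8 | prop-2-en-1-yl 4-hydroxy-2-oxo-2H-pyran-3-carboxylate | C=CCOC(=O)C1=C(O)C=COC1=O | intermediate
9 | prop-2-en-1-yl 4-chloro-2-oxo-2H-pyran-3-carboxylate | C=CCOC(=O)C1=C(Cl)C=COC1=O | intermediate
10 | prop-2-en-1-yl 4-[2-formyl-4-methyl-6-(prop-2-en-1-yloxy)phenoxy]-2-oxo-2H-pyran-3-carboxylate | C=CCOC(=O)C1=C(Oc2c(OCC=C)cc(C)cc2C=O)C=COC1=O | intermediate
11 | (2R)-2-hydroxy-4-methylpentanoic acid | CC(C)C[C@@H](O)C(=O)O | starting material
12 | methyl (2R)-2-methoxy-4-methylpentanoate | CO[C@H](CC(C)C)C(=O)OC | intermediate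
13 | lithium (3R)-3-methoxy-5-methylhex-1-yn-1-olate | CO[C@H](CC(C)C)C#C[O-].[Li+] | intermediate
14 | {[(3R)-3-methoxy-5-methylhex-1-yn-1-yl]oxy}tri(propan-2-yl)silane | CO[C@H](CC(C)C)C#CO[Si](C(C)C)(C(C)C)C(C)C | intermediate
15 | prop-2-en-1-yl 8-[2-formyl-4-methyl-6-(prop-2-en-1-yloxy)phenoxy]-6-[(1R)-1-methoxy-3-methylbutyl]-3-oxo-5-{[tri(propan-2-yl)silyl]oxy}-2-oxabicyclo[2.2.2]octa-5,7-diene-4-carboxylate (bridgehead diastereomers) | O=C1OC2C=C(Oc3c(OCC=C)cc(C)cc3C=O)C1(C(=O)OCC=C)C(O[Si](C(C)C)(C(C)C)C(C)C)=C2[C@@H](CC(C)C)OC | intermediate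
16 | prop-2-en-1-yl 6-[2-formyl-4-methyl-6-(prop-2-en-1-yloxy)phenoxy]-3-[(1R)-1-methoxy-3-methylbutyl]-2-{[tri(propan-2-yl)silyl]oxy}benzoate | CO[C@H](CC(C)C)c1ccc(Oc2c(OCC=C)cc(C)cc2C=O)c(C(=O)OCC=C)c1O[Si](C(C)C)(C(C)C)C(C)C | intermediate
17 | prop-2-en-1-yl 6-[2-formyl-4-methyl-6-(prop-2-en-1-yloxy)phenoxy]-2-methoxy-3-[(1R)-1-methoxy-3-methylbutyl]benzoate | CO[C@H](CC(C)C)c1ccc(Oc2c(OCC=C)cc(C)cc2C=O)c(C(=O)OCC=C)c1OC | intermediate
18 | 6-(2-formyl-6-hydroxy-4-methylphenoxy)-2-methoxy-3-[(1R)-1-methoxy-3-methylbutyl]benzoic acid | COc1c([C@@H](CC(C)C)OC)ccc(Oc2c(O)cc(C)cc2C=O)c1C(=O)O | target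

**Step count and risks**

Total step count: 10. Longest linear sequence: 6 steps (1 → 2 → 4 → 10 → 16 → 17 → 18, or equally 5 → 7 → 8 → 10 → 16 → 17 → 18).

Steps most likely to fail:

Step 8. The 4-aryloxy group lowers the electrophilicity of the pyrone, so the cycloaddition may be too slow at temperatures the siloxyalkyne tolerates. The siloxyalkyne may also add to the ring B aldehyde or displace the aryloxide at C4. The fallback sets out from 10 and comes back at 17; it changes the dienophile to a ketene silyl acetal, the class with the closest precedent for 3-alkoxycarbonyl-2-pyrones, and takes the stereocentre from an asymmetric hydrogenation. Methyl 5-methyl-3-oxohexanoate F1 would be hydrogenated (H2, RuCl2[(R)-BINAP], MeOH) to methyl (3R)-3-hydroxy-5-methylhexanoate F2. Methylation (MeI, Ag2O) would give methyl (3R)-3-methoxy-5-methylhexanoate F3. Enolisation and silylation (LiN(i-Pr)2, Me3SiCl, THF, −78 °C, kept cold to avoid loss of methoxide) would give {[(3R)-1,3-dimethoxy-5-methylhex-1-en-1-yl]oxy}trimethylsilane F4. Heating F4 with 10 in toluene at 80–110 °C should give 17 directly, after cycloaddition and loss of carbon dioxide and trimethylsilanol.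

Step 7. The lithium amide may partly epimerise the alpha-methoxy ester, or the carbenoid rearrangement may be low-yielding with the branched alpha-alkoxy group. The fallback sets out from 12 and comes back at 14. Reduction with i-Bu2AlH (CH2Cl2, −78 °C) would give (2R)-2-methoxy-4-methylpentanal F5. Ohira–Bestmann alkynylation (dimethyl (1-diazo-2-oxopropyl)phosphonate, K2CO3, MeOH, 0 °C) would give (3R)-3-methoxy-5-methylhex-1-yne F6. Deprotonation (n-BuLi, THF, −78 °C) and oxidation of the lithium acetylide with LiOO-t-Bu would give the same ynolate 13, which i-Pr3SiOTf would silylate to 14.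

Step 4. The tricarbonyl compound may lose its acyl group by retro-Claisen cleavage in aqueous acid, or it may close to the isomeric 2-alkoxy-4-pyranone. The fallback sets out from 5 and 4 and comes back at 10, so it also bypasses step 5; it builds the pyrone ring on the aryl enol ether instead. Malonate 5 would be C-acetylated (AcCl, MgCl2, Et3N, MeCN) to di(prop-2-en-1-yl) 2-acetylpropanedioate F7, which would be converted (POCl3, n-Bu3N) into di(prop-2-en-1-yl) 2-(1-chloroethylidene)propanedioate F8. Phenol 4 would be masked (ethane-1,2-diol, p-TsOH, PhMe, Dean–Stark) as 2-(1,3-dioxolan-2-yl)-4-methyl-6-(prop-2-en-1-yloxy)phenol F9, so that the carbanions of the next two stages cannot add to the aldehyde and form a chromene. The phenoxide of F9 would displace the chloride of F8 (K2CO3, MeCN) to give di(prop-2-en-1-yl) 2-{1-[2-(1,3-dioxolan-2-yl)-4-methyl-6-(prop-2-en-1-yloxy)phenoxy]ethylidene}propanedioate F10. Condensation of its activated methyl group with Me2NCH(OMe)2 (PhMe, 90 °C) would give di(prop-2-en-1-yl) 2-{(2E)-3-(dimethylamino)-1-[2-(1,3-dioxolan-2-yl)-4-methyl-6-(prop-2-en-1-yloxy)phenoxy]prop-2-en-1-ylidene}propanedioate F11. Aqueous acid (AcOH–H2O, 60 °C) should then close the pyrone ring and free the aldehyde, giving 10.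

Further compounds
F1 | step 8 | methyl 5-methyl-3-oxohexanoate | CC(C)CC(=O)CC(=O)OC
F2 | step 8 | methyl (3R)-3-hydroxy-5-methylhexanoate | O[C@H](CC(C)C)CC(=O)OC
F3 | step 8 | methyl (3R)-3-methoxy-5-methylhexanoate | CO[C@H](CC(C)C)CC(=O)OC
F4 | step 8 | {[(3R)-1,3-dimethoxy-5-methylhex-1-en-1-yl]oxy}trimethylsilane | CO[C@H](CC(C)C)C=C(OC)O[Si](C)(C)C
F5 | step 7 | (2R)-2-methoxy-4-methylpentanal | CO[C@H](CC(C)C)C=O
F6 | step 7 | (3R)-3-methoxy-5-methylhex-1-yne | CO[C@H](CC(C)C)C#C
F7 | step 4 | di(prop-2-en-1-yl) 2-acetylpropanedioate | CC(=O)C(C(=O)OCC=C)C(=O)OCC=C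
F8 | step 4 | di(prop-2-en-1-yl) 2-(1-chloroethylidene)propanedioate | CC(Cl)=C(C(=O)OCC=C)C(=O)OCC=C
F9 | step 4 | 2-(1,3-dioxolan-2-yl)-4-methyl-6-(prop-2-en-1-yloxy)phenol | C=CCOc1cc(C)cc(C2OCCO2)c1O
F10 | step 4 | di(prop-2-en-1-yl) 2-{1-[2-(1,3-dioxolan-2-yl)-4-methyl-6-(prop-2-en-1-yloxy)phenoxy]ethylidene}propanedioate | CC(Oc1c(OCC=C)cc(C)cc1C1OCCO1)=C(C(=O)OCC=C)C(=O)OCC=C
F11 | step 4 | di(prop-2-en-1-yl) 2-{(2E)-3-(dimethylamino)-1-[2-(1,3-dioxolan-2-yl)-4-methyl-6-(prop-2-en-1-yloxy)phenoxy]prop-2-en-1-ylidene}propanedioate | CN(C)/C=C/C(Oc1c(OCC=C)cc(C)cc1C1OCCO1)=C(C(=O)OCC=C)C(=O)OCC=C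
A1 | direct plan | 3-(benzyloxy)-2-hydroxy-5-methylbenzaldehyde | O=Cc1cc(C)cc(OCc2ccccc2)c1O
A2 | direct plan | benzyl 6-fluoro-3-formyl-2-methoxybenzoate | COc1c(C(=O)OCc2ccccc2)c(F)ccc1C=O
A3 | direct plan | benzyl 6-[2-(benzyloxy)-6-formyl-4-methylphenoxy]-3-formyl-2-methoxybenzoate | COc1c(C=O)ccc(Oc2c(OCc3ccccc3)cc(C)cc2C=O)c1C(=O)OCc1ccccc1
A4 | direct plan | benzyl 6-[2-(benzyloxy)-6-(dimethoxymethyl)-4-methylphenoxy]-3-(dimethoxymethyl)-2-methoxybenzoate | COc1c(C(OC)OC)ccc(Oc2c(OCc3ccccc3)cc(C)cc2C(OC)OC)c1C(=O)OCc1ccccc1
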